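**Plan**
Cuts: C7=C8 (C10 ring sulfone + C30 polyenal), C7'=C8' (C10 geranyl ylide + C20 dialdehyde), C11=C12 together with C11'=C12' (two C5 phosphonates + C10 dialdehyde), and last C6–C7 at the ring.
Enabling feature: in the six-membered ε ring, C6 bears the exocyclic C7 and is allylic to the unconjugated C4=C5 alkene (methyl on C5), and the gem-dimethyl carbon C1 is its other neighbour. Moving the alkene to C5=C6 and tying C7 to an oxygen on C4 uncovers a cyclohexenyl oxymethyl carbanion, the precursor of a [2,3]-Wittig shift.
Ring: the only ring is closed at the outset by Michael addition and aldol condensation. Afterwards it is only reorganised.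
Chain: C5 + C10 + C5 gives the C20 core, geranyl is added at C7'=C8', and the ring end is added last at C7=C8.
Stereochemistry: C6, the sole stereocentre, comes from an (S)-carbinol at C4 set by catalyst-controlled ketone reduction and relayed suprafacially to (R)-C6. The E alkenes come from E building blocks, E-selective olefinations and a closing equilibration.

Key step: step 4

Assumption: carotenoid numbering is used (ring C1–C6, chain from C7, primed numbers for the acyclic half), compounds 6 and 17 are taken as commercial, and all polyenes are handled under argon in dim light.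

Step 1
Reactants: 1 isobutyraldehyde (2-methylpropanal); 2 pent-1-en-3-one (ethyl vinyl ketone)
Product: 4 2,4,4-trimethylcyclohex-2-en-1-one, via 2,2-dimethyl-5-oxoheptanal 3 (not isolated)
Conditions: conc. H2SO4 (cat.), toluene, 45 °C, then reflux (Dean–Stark)
Reagents that add atoms: none
Why: Acid-catalysed Robinson-type annulation in which the enol of 1 adds to 2 (Michael addition) and, in keto aldehyde 3, only the ethyl CH2 of the ketone can reach the non-enolisable formyl group through a six-membered ring, so the aldol condensation should give 4 as the single enone.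

Step 2
Reactants: 4 2,4,4-trimethylcyclohex-2-en-1-one
Product: 5 (S)-2,4,4-trimethylcyclohex-2-en-1-ol
Conditions: (R)-1-methyl-3,3-diphenyltetrahydro-1H,3H-pyrrolo[1,2-c][1,3,2]oxazaborole (10 mol %), BH3·SMe2, THF, −20 °C, slow addition of 4; MeOH, aqueous work-up
Reagents that add atoms: none
Why: Corey–Bakshi–Shibata reduction in which the C2 methyl makes the alkenyl arm the large substituent, so the ketone binds the catalyst boron through the lone pair on the CH2 side and hydride reaches one carbonyl face only, which sets the (S)-carbinol centre by catalyst control in a 1,2-reduction.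

Step 3
Reactants: 5 (S)-2,4,4-trimethylcyclohex-2-en-1-ol; 6 tributyl(iodomethyl)stannane
Product: 8 tributyl({[(1S)-2,4,4-trimethylcyclohex-2-en-1-yl]oxy}methyl)stannane, via potassium alkoxide 7 (not isolated)
Conditions: KH, THF, 0 °C; then 6, 0 °C → rt
Reagents that add atoms: none
Why: Williamson etherification in which alkoxide 7 displaces iodide from the unhindered CH2 of 6, and since the C–O bond at the stereocentre is never broken the (S) configuration is retained.

Step 4
Reactants: 8 tributyl({[(1S)-2,4,4-trimethylcyclohex-2-en-1-yl]oxy}methyl)stannane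
Product: 11 (R)-α-cyclogeraniol ([(1R)-2,6,6-trimethylcyclohex-2-en-1-yl]methanol), via lithiomethyl ether 9 (not isolated), via lithium alkoxide 10 (not isolated)
Conditions: n-BuLi (1.2 equiv), THF, −78 → −40 °C; H2O
Reagents that add atoms: none
Why: Tin–lithium exchange converts 8 into the unstabilised oxymethyllithium 9, whose carbanion carbon (the future C7) bonds to C6 while the C4–O bond breaks and the ring alkene moves from C5=C6 to C4=C5, a concerted [2,3]-sigmatropic shift through a five-membered envelope that is made irreversible by the passage from a carbanion to alkoxide 10. The closest known reaction type is the Still–Wittig rearrangement of cyclohexenyl stannylmethyl ethers, which is established to run with 1,3-transfer of chirality. No ring is closed, the six-membered ring of step 1 being kept and only its alkene transposed. The new stereocentre C6 is controlled solely by the C4 carbinol centre, because the carbanion is tied to the C4 oxygen by a single CH2 unit and cannot get to the opposite ring face, so the (S)-ether delivers C7 suprafacially and gives (R)-C6 as C4 becomes sp2. The step needs [2,3]- rather than [1,2]-migration and bond formation next to quaternary C1: allylic 1,2-strain with the C5 methyl holds the C4–O bond pseudoaxial and aligned with the π orbitals, the two pseudoaxial allylic positions of that half-chair lie on opposite faces so that the axial C1 methyl is turned away from the migrating CH2Li and only the equatorial one flanks the unsubstituted terminus C6, and the low temperature disfavours the radical-pair [1,2] route. As alkoxide 10 cannot return, the outcome is kinetic, and the alkene is left at C4=C5 where the ε end group needs it rather than at the tetrasubstituted C5=C6 position of the β series.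

Step 5
Reactants: 11 (R)-α-cyclogeraniol
Product: 12 1-phenyl-5-({[(1R)-2,6,6-trimethylcyclohex-2-en-1-yl]methyl}sulfanyl)-1H-tetrazole
Conditions: 1-phenyl-1H-tetrazole-5-thiol, PPh3, diisopropyl azodicarboxylate, THF, 0 °C → rt
Reagents that add atoms: 1-phenyl-1H-tetrazole-5-thiol, Sc1nnnn1-c1ccccc1
Why: Mitsunobu thioetherification in which the alkoxyphosphonium salt of the primary carbinol is displaced at C7 by the soft, acidic heteroaryl thiol in an SN2 reaction under neutral conditions, so neither C6 nor the ring alkene is involved.

Step 6
Reactants: 12 1-phenyl-5-({[(1R)-2,6,6-trimethylcyclohex-2-en-1-yl]methyl}sulfanyl)-1H-tetrazole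
Product: 13 1-phenyl-5-({[(1R)-2,6,6-trimethylcyclohex-2-en-1-yl]methyl}sulfonyl)-1H-tetrazole (C10 ring sulfone)
Conditions: (NH4)6Mo7O24·4H2O (10 mol %), 30% aq. H2O2, EtOH, 0 °C → rt
Reagents that add atoms: hydrogen peroxide, OO
Why: Molybdate-catalysed peroxide oxidation of a sulfide to the sulfone, in which the peroxomolybdate attacks sulfur much faster than a hindered trisubstituted alkene, the chemoselectivity routinely relied on for unsaturated tetrazolyl sulfones.

Step 7
Reactants: 14 ethyl tiglate (ethyl (E)-2-methylbut-2-enoate)
Product: 15 ethyl (E)-4-bromo-2-methylbut-2-enoate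
Conditions: N-bromosuccinimide, 2,2'-azobis(2-methylpropionitrile) (2 mol %), PhCF3, reflux; fractional distillation
Reagents that add atoms: N-bromosuccinimide, O=C1CCC(=O)N1Br
Why: Wohl–Ziegler allylic bromination in which hydrogen abstraction at the C4 methyl gives the ester-conjugated allyl radical and bromine is taken up at its primary terminus, so the conjugated E-enoate is kept and the regioisomeric bromide is removed by distillation.

Step 8
Reactants: 15 ethyl (E)-4-bromo-2-methylbut-2-enoate
Product: 16 ethyl (E)-4-(diethoxyphosphoryl)-2-methylbut-2-enoate (C5 phosphonate)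
Conditions: P(OEt)3, neat, 140 °C, EtBr distilled off
Reagents that add atoms: triethyl phosphite, CCOP(OCC)OCC
Why: Michaelis–Arbuzov reaction, that is SN2 attack of phosphorus on the primary allylic bromide followed by dealkylation of the phosphonium ion by bromide, which leaves the E-enoate untouched.

Step 9
Reactants: 16 C5 phosphonate (2 equiv); 17 (2E,4E,6E)-2,7-dimethylocta-2,4,6-trienedial (C10 dialdehyde)
Product: 19 crocetin diethyl ester (all-E diethyl 8,8'-diapocarotene-8,8'-dioate), via sodium phosphonate carbanion 18 (not isolated)
Conditions: NaH (2.2 equiv), THF, 0 °C; then 17, 0 °C → rt; crystallisation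
Reagents that add atoms: none
Why: Twofold Horner–Wadsworth–Emmons olefination in which the ester-stabilised vinylogous carbanion 18 reacts at the carbon next to phosphorus with both formyl groups of 17 and, adding reversibly as a stabilised anion, should form C11=C12 and C11'=C12' as E alkenes, the sparingly soluble all-E diester crystallising out.

Step 10
Reactants: 19 crocetin diethyl ester
Product: 20 all-E 8,8'-diapocarotene-8,8'-diol
Conditions: i-Bu2AlH (5 equiv), CH2Cl2, −40 → 0 °C; aq. potassium sodium tartrate
Reagents that add atoms: none
Why: Aluminium hydride reduction of conjugated esters, in which two 1,2-hydride deliveries per ester give the bis-allylic diol and the heptaene is not attacked.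

Step 11
Reactants: 20 all-E 8,8'-diapocarotene-8,8'-diol
Product: 21 crocetindial (all-E 8,8'-diapocarotene-8,8'-dial, C20)
Conditions: activated MnO2 (excess), CH2Cl2, rt, dark
Reagents that add atoms: none
Why: MnO2 oxidation, selective for allylic (here polyenylic) alcohols, stops at the aldehyde and is neutral, so the all-E chain is preserved.

Step 12
Reactants: 22 geranyl bromide ((E)-1-bromo-3,7-dimethylocta-2,6-diene)
Product: 23 geranyltriphenylphosphonium bromide
Conditions: PPh3, toluene, rt
Reagents that add atoms: triphenylphosphine, c1ccc(cc1)P(c1ccccc1)c1ccccc1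
Why: Quaternisation of PPh3 by SN2 attack on a primary allylic bromide at room temperature, with the salt precipitating from toluene so that the E alkene of the geranyl unit is not disturbed.

Step 13
Reactants: 23 geranyltriphenylphosphonium bromide; 21 crocetindial (3 equiv)
Product: 26 all-E apo-8'-lycopenal (8'-apo-ψ-caroten-8'-al, C30), via geranylidene ylide 24 (not isolated), via 7'E/7'Z apo-8'-lycopenal 25 (not isolated)
Conditions: NaOMe (1.0 equiv, slow addition), CH2Cl2/MeOH, 0 °C → rt; then heptane, reflux, Ar, dark; SiO2 (surplus 21 recovered)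
Reagents that add atoms: none
Why: Wittig olefination in which ylide 24 is generated slowly in front of a threefold excess of 21, so it is captured by the dialdehyde rather than by 26 and its short lifetime protects the C5'=C6' geometry, while the sterically hindered 7'Z bond of mixture 25, lying inside the conjugated chain, relaxes to E on heating.

Step 14
Reactants: 13 C10 ring sulfone; 26 all-E apo-8'-lycopenal
Product: 28 (6R)-δ-carotene as a 7E/7Z mixture, via potassium sulfonyl carbanion 27 (not isolated)
Conditions: KN(SiMe3)2 (1.0 equiv), THF, −78 °C, 30 min; then 26 in THF, −78 °C → rt, dark; H2O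
Reagents that add atoms: none
Why: Julia–Kocienski olefination in which carbanion 27, preformed with exactly one equivalent of base so that none is left for the polyenal or for the doubly allylic C6–H of the product, adds to the formyl group, and Smiles transfer of the tetrazole with loss of SO2 and the tetrazolate forms C7=C8, mainly E because the bulky ring and the polyene-stabilised open intermediate favour the anti arrangement, with C6 (β to sulfur) never deprotonated.

Step 15
Reactants: 28 (6R)-δ-carotene as a 7E/7Z mixture
Product: 29 (6R)-δ-carotene ((6R)-ε,ψ-carotene, all-E), the target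
Conditions: heptane, reflux, Ar, dark; cooling, crystallisation (CH2Cl2/MeOH)
Reagents that add atoms: none
Why: Thermal E/Z isomerisation of a polyene under thermodynamic control coupled to crystallisation, in which the all-E isomer is both the most stable and the least soluble and is drained from the mixture with residual Z isomers staying in the mother liquor, while the neutral medium leaves the C6–H bond and the ε alkene in place.

**Compound list**
1 | isobutyraldehyde | CC(C)C=O | starting material
2 | pent-1-en-3-one (ethyl vinyl ketone) | C=CC(=O)CC | starting material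
3 | 2,2-dimethyl-5-oxoheptanal | CCC(=O)CCC(C)(C)C=O | intermediate
4 | 2,4,4-trimethylcyclohex-2-en-1-one | CC1=CC(C)(C)CCC1=O | intermediate
5 | (S)-2,4,4-trimethylcyclohex-2-en-1-ol | O[C@@H]1C(C)=CC(C)(C)CC1 | intermediate
6 | tributyl(iodomethyl)stannane | CCCC[Sn](CCCC)(CCCC)CI | starting material
7 | potassium (S)-2,4,4-trimethylcyclohex-2-en-1-olate | [K+].[O-][C@@H]1C(C)=CC(C)(C)CC1 | intermediate
8 | tributyl({[(1S)-2,4,4-trimethylcyclohex-2-en-1-yl]oxy}methyl)stannane | CCCC[Sn](CCCC)(CCCC)CO[C@@H]1C(C)=CC(C)(C)CC1 | intermediate
9 | {[(1S)-2,4,4-trimethylcyclohex-2-en-1-yl]oxy}methyllithium | [Li]CO[C@@H]1C(C)=CC(C)(C)CC1 | intermediate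
10 | lithium [(1R)-2,6,6-trimethylcyclohex-2-en-1-yl]methanolate | [Li+].[O-]C[C@H]1C(C)=CCCC1(C)C | intermediate
11 | (R)-α-cyclogeraniol | OC[C@H]1C(C)=CCCC1(C)C | intermediate
12 | 1-phenyl-5-({[(1R)-2,6,6-trimethylcyclohex-2-en-1-yl]methyl}sulfanyl)-1H-tetrazole | S(C[C@H]1C(C)=CCCC1(C)C)c1nnnn1-c1ccccc1 | intermediate
13 | 1-phenyl-5-({[(1R)-2,6,6-trimethylcyclohex-2-en-1-yl]methyl}sulfonyl)-1H-tetrazole | O=S(=O)(C[C@H]1C(C)=CCCC1(C)C)c1nnnn1-c1ccccc1 | intermediate
14 | ethyl tiglate | CCOC(=O)/C(C)=C/C | starting material
15 | ethyl (E)-4-bromo-2-methylbut-2-enoate | CCOC(=O)/C(C)=C/CBr | intermediate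
16 | ethyl (E)-4-(diethoxyphosphoryl)-2-methylbut-2-enoate | CCOC(=O)/C(C)=C/CP(=O)(OCC)OCC | intermediate
17 | (2E,4E,6E)-2,7-dimethylocta-2,4,6-trienedial | O=C/C(C)=C/C=C/C=C(C)/C=O | starting material
18 | sodium salt of the C4 carbanion of 16 | [Na+].CCOC(=O)/C(C)=C/[CH-]P(=O)(OCC)OCC | intermediate
19 | crocetin diethyl ester | CCOC(=O)/C(C)=C/C=C/C(C)=C/C=C/C=C(C)/C=C/C=C(C)/C(=O)OCC | intermediate
20 | all-E 8,8'-diapocarotene-8,8'-diol | OC/C(C)=C/C=C/C(C)=C/C=C/C=C(C)/C=C/C=C(C)/CO | intermediate
21 | crocetindial | O=C/C(C)=C/C=C/C(C)=C/C=C/C=C(C)/C=C/C=C(C)/C=O | intermediate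
22 | geranyl bromide | CC(C)=CCC/C(C)=C/CBr | starting material
23 | geranyltriphenylphosphonium bromide | CC(C)=CCC/C(C)=C/C[P+](c1ccccc1)(c1ccccc1)c1ccccc1.[Br-] | intermediate
24 | geranylidenetriphenylphosphorane | CC(C)=CCC/C(C)=C/C=P(c1ccccc1)(c1ccccc1)c1ccccc1 | intermediate
25 | apo-8'-lycopenal, 7'E/7'Z mixture | CC(C)=CCC/C(C)=C/C=CC(/C)=C/C=C/C(C)=C/C=C/C=C(C)/C=C/C=C(C)/C=O | intermediate
26 | all-E apo-8'-lycopenal | CC(C)=CCC/C(C)=C/C=C/C(C)=C/C=C/C(C)=C/C=C/C=C(C)/C=C/C=C(C)/C=O | intermediate
27 | potassium salt of the C7 carbanion of 13 | [K+].O=S(=O)([CH-][C@H]1C(C)=CCCC1(C)C)c1nnnn1-c1ccccc1 | intermediate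
28 | (6R)-δ-carotene, 7E/7Z mixture | CC(C)=CCC/C(C)=C/C=C/C(C)=C/C=C/C(C)=C/C=C/C=C(C)/C=C/C=C(C)/C=C[C@H]1C(C)=CCCC1(C)C | intermediate
29 | (6R)-δ-carotene, all-E | CC(C)=CCC/C(C)=C/C=C/C(C)=C/C=C/C(C)=C/C=C/C=C(C)/C=C/C=C(C)/C=C/[C@H]1C(C)=CCCC1(C)C | target

**Step count**
Total: 15 steps. Longest linear sequence: 8 steps (1–6, 14, 15). The C20 branch (7–11, 13–15) is equally long.

**Steps most likely to fail**

Step 4. The lithiomethyl ether may be protonated, or may drift into the [1,2]-migration with loss of chirality transfer, before it can bond to C6 next to the quaternary carbon. The fallback keeps the same C6–C7 bond and the same face but replaces the carbanion by a neutral carbene. It sets out from 5 and returns at 11. Heating 5 with N,N-dimethylformamide dimethyl acetal in xylene (Büchi rearrangement) should exchange one methoxy group to give the mixed amide acetal F1. Loss of methanol gives the alkoxy(dimethylamino)carbene F2, and its suprafacial [2,3] shift gives (1R)-N,N,2,6,6-pentamethylcyclohex-2-ene-1-carboxamide F3. Reduction of this hindered tertiary amide with LiH2NBH3 in THF gives 11. The C6–H bond is α to a weakly acidifying amide only for this one stage.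

Step 14. Addition of the hindered, β-branched carbanion may be slow or reversible, because the polyenal is sparingly soluble in the cold and its formyl group is deactivated by nine conjugated double bonds. Self-condensation of the sulfone could then take over, and a Z bond at the chain terminus would be corrected only slowly by heat. The fallback moves the hindered olefination to a small, soluble, electrophilic aldehyde and closes the long chain by a polyene Wittig reaction in a C15 + C10 + C15 order. It sets out from 13 and 17 and returns at 29.
- Ring half: carbanion 27 and commercial (E)-4-acetoxy-2-methylbut-2-enal should give, by Julia–Kocienski olefination, the ring-end C15 dienyl acetate F4. PPh3·HBr converts it into the ring-end C15 phosphonium bromide F5.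
- Acyclic half: commercial (3E,5E)-pseudoionone and vinylmagnesium bromide give vinyl-ψ-ionol F6. PPh3·HBr gives the acyclic C15 phosphonium bromide F7, and its ylide F8 (NaOMe) olefinates one formyl group of 17 to apo-12'-lycopenal F9.
- Union: the ylide F10 made from F5 (NaOMe) and F9 then form C11=C12 as the 11E/11Z δ-carotene mixture F11. Its hindered in-chain Z bond isomerises readily under the heating and crystallisation of step 15 to give 29.

Step 2. Facial discrimination in the ketone reduction may be insufficient, or hydroboration may compete. Any loss of enantiomeric purity here is carried unchanged to C6, and no crystalline intermediate follows until the end. The fallback replaces catalyst control by an enzymatic kinetic resolution. It sets out from 4 and returns at 5. Luche reduction (NaBH4, CeCl3·7H2O, MeOH) gives racemic 2,4,4-trimethylcyclohex-2-en-1-ol F12. Transesterification with vinyl acetate over immobilised Candida antarctica lipase B in methyl tert-butyl ether should, following the usual enantiopreference of lipases for secondary alcohols, acylate the (R)-enantiomer to (R)-2,4,4-trimethylcyclohex-2-en-1-yl acetate F13 and leave 5 unreacted. Running the acylation past half conversion raises the optical purity of 5. The same acylation can also polish material from step 2.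

**Further compounds**
F1 | step 4 | 1-methoxy-N,N-dimethyl-1-{[(1S)-2,4,4-trimethylcyclohex-2-en-1-yl]oxy}methanamine | COC(N(C)C)O[C@@H]1C(C)=CC(C)(C)CC1
F2 | step 4 | (dimethylamino){[(1S)-2,4,4-trimethylcyclohex-2-en-1-yl]oxy}carbene | CN(C)[C]O[C@@H]1C(C)=CC(C)(C)CC1
F3 | step 4 | (1R)-N,N,2,6,6-pentamethylcyclohex-2-ene-1-carboxamide | CN(C)C(=O)[C@H]1C(C)=CCCC1(C)C
F4 | step 14 | (2E,4E)-3-methyl-5-[(1R)-2,6,6-trimethylcyclohex-2-en-1-yl]penta-2,4-dien-1-yl acetate | CC(=O)OC/C=C(C)/C=C/[C@H]1C(C)=CCCC1(C)C
F5 | step 14 | {(2E,4E)-3-methyl-5-[(1R)-2,6,6-trimethylcyclohex-2-en-1-yl]penta-2,4-dien-1-yl}triphenylphosphonium bromide | c1ccccc1[P+](c1ccccc1)(c1ccccc1)C/C=C(C)/C=C/[C@H]1C(C)=CCCC1(C)C.[Br-]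
F6 | step 14 | vinyl-ψ-ionol (racemic (4E,6E)-3,7,11-trimethyldodeca-1,4,6,10-tetraen-3-ol) | CC(C)=CCC/C(C)=C/C=C/C(C)(O)C=C
F7 | step 14 | [(2E,4E,6E)-3,7,11-trimethyldodeca-2,4,6,10-tetraen-1-yl]triphenylphosphonium bromide | CC(C)=CCC/C(C)=C/C=C/C(C)=C/C[P+](c1ccccc1)(c1ccccc1)c1ccccc1.[Br-]
F8 | step 14 | ylide of F7 | CC(C)=CCC/C(C)=C/C=C/C(C)=C/C=P(c1ccccc1)(c1ccccc1)c1ccccc1
F9 | step 14 | all-E apo-12'-lycopenal (C25) | CC(C)=CCC/C(C)=C/C=C/C(C)=C/C=C/C(C)=C/C=C/C=C(C)/C=O
F10 | step 14 | ylide of F5 | c1ccccc1P(c1ccccc1)(c1ccccc1)=C/C=C(C)/C=C/[C@H]1C(C)=CCCC1(C)C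
F11 | step 14 | (6R)-δ-carotene, 11E/11Z mixture | CC(C)=CCC/C(C)=C/C=C/C(C)=C/C=C/C(C)=C/C=C/C=C(\C)C=C/C=C(C)/C=C/[C@H]1C(C)=CCCC1(C)C
F12 | step 2 | racemic 2,4,4-trimethylcyclohex-2-en-1-ol | OC1C(C)=CC(C)(C)CC1
F13 | step 2 | (R)-2,4,4-trimethylcyclohex-2-en-1-yl acetate | CC(=O)O[C@H]1C(C)=CC(C)(C)CC1
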